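**Retrosynthetic overview**
1. The target comes from its octa-O-benzyl ether by neutral hydrogenolysis in the last step, so C2 never meets base.
2. Both O1–C2 bonds are cut at once. This gives one acyclic precursor carrying a 2'-hydroxychalcone (future flavanone ring C) and an o-hydroxyaryl 1,3-diketone (future flavone ring C). In the forward direction a catalytic asymmetric oxa-Michael addition sets 2S, and acid cyclodehydration follows in the same flask.
3. The chalcone C=C comes from a Claisen–Schmidt condensation of a biaryl aldehyde with di-O-benzylphloroacetophenone.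
4. The biaryl C5'–C8'' bond comes from a Suzuki coupling of a 3-iodo-2-hydroxyaryl diketone with the boronate of di-O-benzyl-5-bromoprotocatechualdehyde. The diketone comes from a crossed Claisen condensation.
5. Ring order: the four benzene rings are bought. Flavanone ring C closes first and flavone ring C second, both in the penultimate step.

Assumption: the three benzene building blocks are bought as catalogue chemicals; the thiourea pseudoenantiomer is chosen to give the 2S product (checked by CD, positive band near 330 nm and negative band near 290 nm); the tri-ortho-substituted biaryl axis rotates freely enough that no axial stereoelement has to be set.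

**Step 1**
Reactants: 1 1-[2,4-bis(benzyloxy)-6-hydroxyphenyl]ethan-1-one
Product: 2 1-[4,6-bis(benzyloxy)-2-hydroxy-3-iodophenyl]ethan-1-one
Conditions: NIS (1.05 equiv), DMF, 0 °C to rt, dark, 4 h
Reagents that add atoms: N-iodosuccinimide, O=C1CCC(=O)N1I
Why: Electrophilic aromatic iodination, in which the free chelated phenol directs ortho and C3 (between OH and OBn) is less crowded than C5 (between two OBn groups), so one equivalent of NIS gives the 3-iodide.

**Step 2**
Reactants: 2 1-[4,6-bis(benzyloxy)-2-hydroxy-3-iodophenyl]ethan-1-one; 3 methyl 3,4-bis(benzyloxy)benzoate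
Product: 4 1-[4,6-bis(benzyloxy)-2-hydroxy-3-iodophenyl]-3-[3,4-bis(benzyloxy)phenyl]propane-1,3-dione (mainly enol)
Conditions: LiHMDS (4 equiv), THF, −78 °C; then 3 (1.2 equiv), −78 °C to rt, 16 h; 1 M HCl
Reagents that add atoms: none
Why: Crossed Claisen condensation (direct version of the Baker–Venkataraman acylation), in which the phenoxide/enolate dianion of the methyl ketone attacks the non-enolisable ester, the product is drained off as its stabilised diketonate, and LiHMDS leaves the aryl iodide alone.

**Step 3**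
Reactants: 5 3-bromo-4,5-dihydroxybenzaldehyde
Product: 6 3,4-bis(benzyloxy)-5-bromobenzaldehyde
Conditions: BnBr (2.4 equiv), K2CO3 (3 equiv), DMF, 60 °C, 6 h
Reagents that add atoms: benzyl bromide, BrCc1ccccc1
Why: Williamson ether synthesis on both acidic catechol hydroxyls, with the aldehyde and the aryl bromide inert to carbonate.

**Step 4**
Reactants: 6 3,4-bis(benzyloxy)-5-bromobenzaldehyde; 4 1-[4,6-bis(benzyloxy)-2-hydroxy-3-iodophenyl]-3-[3,4-bis(benzyloxy)phenyl]propane-1,3-dione
Product: 8 3,4-bis(benzyloxy)-5-[4,6-bis(benzyloxy)-3-{3-[3,4-bis(benzyloxy)phenyl]-3-oxopropanoyl}-2-hydroxyphenyl]benzaldehyde, via pinacol boronate 7 (not isolated)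
Conditions: 6 (1.4 equiv), B2pin2 (1.45 equiv), Pd2(dba)3 (2 mol %), XPhos (8 mol %), KOAc (3 equiv), dioxane, 90 °C, 4 h; then 4 (1 equiv), aq K3PO4 (5 equiv), 80 °C, 12 h
Reagents that add atoms: bis(pinacolato)diboron, CC1(C)OB(OC1(C)C)B1OC(C)(C)C(C)(C)O1 (boron group of 7 only, lost again on the way to 8)
Why: Miyaura borylation followed in the same flask by Suzuki–Miyaura coupling, in which the bromide is fully borylated before the iodide is added and the bulky biarylphosphine on zerovalent palladium handles the tri-ortho-substituted biaryl, as in 8-iodoflavone couplings.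

**Step 5**
Reactants: 8 biaryl aldehyde-diketone (name as in step 4); 1 1-[2,4-bis(benzyloxy)-6-hydroxyphenyl]ethan-1-one
Product: 9 1-{4,6-bis(benzyloxy)-3-[2,3-bis(benzyloxy)-5-{(E)-3-[2,4-bis(benzyloxy)-6-hydroxyphenyl]-3-oxoprop-1-en-1-yl}phenyl]-2-hydroxyphenyl}-3-[3,4-bis(benzyloxy)phenyl]propane-1,3-dione
Conditions: 1 (1.5 equiv), KOH (50% aq, 20 equiv), EtOH/THF 2:1, rt, 48 h; 1 M HCl to pH 5 at 0 °C
Reagents that add atoms: none
Why: Claisen–Schmidt condensation, in which the diketone sits as an unreactive phenoxide/diketonate dianion whose aldol adducts revert in aqueous hydroxide, while the methyl ketone enolate of 1 gives the (E)-chalcone phenoxide irreversibly by E1cB loss of water.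

**Step 6**
Reactants: 9 chalcone-diketone (name as in step 5)
Product: 11 (2S)-5,7-bis(benzyloxy)-2-{3,4-bis(benzyloxy)-5-[5,7-bis(benzyloxy)-2-(3,4-bis(benzyloxy)phenyl)-4-oxo-4H-chromen-8-yl]phenyl}chroman-4-one, via flavanone-diketone 10 (not isolated)
Conditions: N-[3,5-bis(trifluoromethyl)phenyl]-N'-(6'-methoxycinchonan-9-yl)thiourea (20 mol %; 9-epi-quinidine or 9-epi-quinine series, the one that delivers the (2S)-flavanone), toluene (0.05 M), 0 °C, 72 h (until the orange chalcone is gone by HPLC); then TsOH·H2O (0.6 equiv), 60 °C, 2 h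
Reagents that add atoms: none
Why: Proposed new method: an enantioselective intramolecular oxa-Michael addition is run on a non-activated 2'-hydroxychalcone and telescoped with an acid cyclodehydration so that both pyranone rings close in one flask; the quinuclidine nitrogen takes the proton of the chelated 2'-OH while the thiourea binds the enone carbonyl, which the 6'-benzyloxy group twists out of the arene plane (more electrophilic enone, equilibrium far on the flavanone side, slow retro-addition at 0 °C), so the phenoxide adds 6-endo-trig to one face of the (E)-alkene and sets C2 as S; TsOH then protonates the amine before warming, which stops base-mediated ring opening, and dehydrates the hemiketal of the o-hydroxyaryl 1,3-diketone through the only free ortho OH, which fixes the 8-aryl flavone regiochemistry; the closest known reaction types are the cinchona-alkaloid and cinchona-thiourea catalysed oxa-Michael cyclisations of o-tigloylphenols and of 2-hydroxyaryl alkylidene β-ketoesters (the latter followed by TsOH at 80 °C without loss of ee) and the acid cyclodehydration that ends a Baker–Venkataraman flavone synthesis.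

**Step 7**
Reactants: 11 (2S)-octa-O-benzyl biflavonoid (name as in step 6)
Product: 12 (2S)-2-{3-[2-(3,4-dihydroxyphenyl)-5,7-dihydroxy-4-oxo-4H-chromen-8-yl]-4,5-dihydroxyphenyl}-5,7-dihydroxychroman-4-one (target)
Conditions: H2 (1 atm), 10% Pd/C, THF/MeOH 1:1, rt, 6 h
Reagents that add atoms: none
Why: Catalytic hydrogenolysis of the eight benzyl ethers under neutral conditions, in which the flavone C2=C3 bond and the aryl ketone survive 1 atm of H2 at rt and no acid or base is present to open the flavanone ring, so C2 stays S.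

**Compound list**
1 | 1-[2,4-bis(benzyloxy)-6-hydroxyphenyl]ethan-1-one | CC(=O)c1c(O)cc(OCc2ccccc2)cc1OCc1ccccc1 | starting material
2 | 1-[4,6-bis(benzyloxy)-2-hydroxy-3-iodophenyl]ethan-1-one | CC(=O)c1c(O)c(I)c(OCc2ccccc2)cc1OCc1ccccc1 | intermediate
3 | methyl 3,4-bis(benzyloxy)benzoate | COC(=O)c1ccc(OCc2ccccc2)c(OCc2ccccc2)c1 | starting material
4 | iodo-diketone (step 2 product) | O=C(CC(=O)c1ccc(OCc2ccccc2)c(OCc2ccccc2)c1)c1c(O)c(I)c(OCc2ccccc2)cc1OCc1ccccc1 | intermediate
5 | 3-bromo-4,5-dihydroxybenzaldehyde | O=Cc1cc(O)c(O)c(Br)c1 | starting material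
6 | 3,4-bis(benzyloxy)-5-bromobenzaldehyde | O=Cc1cc(OCc2ccccc2)c(OCc2ccccc2)c(Br)c1 | intermediate
7 | 3,4-bis(benzyloxy)-5-(4,4,5,5-tetramethyl-1,3,2-dioxaborolan-2-yl)benzaldehyde (not isolated) | O=Cc1cc(OCc2ccccc2)c(OCc2ccccc2)c(B2OC(C)(C)C(C)(C)O2)c1 | intermediate
8 | biaryl aldehyde-diketone (step 4 product) | O=Cc1cc(OCc2ccccc2)c(OCc2ccccc2)c(-c2c(O)c(C(=O)CC(=O)c3ccc(OCc4ccccc4)c(OCc4ccccc4)c3)c(OCc3ccccc3)cc2OCc2ccccc2)c1 | intermediate
9 | (E)-chalcone-diketone (step 5 product) | O=C(/C=C/c1cc(OCc2ccccc2)c(OCc2ccccc2)c(-c2c(O)c(C(=O)CC(=O)c3ccc(OCc4ccccc4)c(OCc4ccccc4)c3)c(OCc3ccccc3)cc2OCc2ccccc2)c1)c1c(O)cc(OCc2ccccc2)cc1OCc1ccccc1 | intermediate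
10 | (2S)-flavanone-diketone, flavanone ring C closed and diketone still open (not isolated) | O=C1C[C@@H](c2cc(OCc3ccccc3)c(OCc3ccccc3)c(-c3c(O)c(C(=O)CC(=O)c4ccc(OCc5ccccc5)c(OCc5ccccc5)c4)c(OCc4ccccc4)cc3OCc3ccccc3)c2)Oc2cc(OCc3ccccc3)cc(OCc3ccccc3)c21 | intermediate
11 | (2S)-octa-O-benzyl biflavonoid (step 6 product) | O=C1C[C@@H](c2cc(OCc3ccccc3)c(OCc3ccccc3)c(-c3c(OCc4ccccc4)cc(OCc4ccccc4)c4c(=O)cc(-c5ccc(OCc6ccccc6)c(OCc6ccccc6)c5)oc34)c2)Oc2cc(OCc3ccccc3)cc(OCc3ccccc3)c21 | intermediate
12 | (2S)-2,3-dihydro-5',8''-biluteolin, CNP0224656.1 | O=C1C[C@@H](c2cc(O)c(O)c(-c3c(O)cc(O)c4c(=O)cc(-c5ccc(O)c(O)c5)oc34)c2)Oc2cc(O)cc(O)c21 | target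

**Totals**
- Total step count: 7.
- Longest linear sequence: 6 (steps 1, 2, 4, 5, 6, 7).
- The ee is read on 11 by chiral HPLC. Compound 11 can be recrystallised to raise the ee before step 7.

**Three steps most likely to fail**

Step 6 carries the most risk.
- The chalcone has no extra activating group, so the cyclisation may be slow or only moderately selective.
- The acidic diketone may tie up part of the catalyst.
- Chalcone left over at the acid stage stays largely open and has to be removed as a coloured band.

The fallback sets out from 9 and comes back at 11. NaOAc in refluxing EtOH/THF closes the flavanone without stereocontrol. TsOH in toluene at 60 °C then closes the flavone and gives the racemic octabenzyl biflavonoid F1. A kinetic resolution by asymmetric transfer hydrogenation follows, with RuCl(p-cymene)[(R,R)-TsDPEN] and HCO2H/Et3N in EtOAc, stopped near 52% conversion. It reduces the 2R ketone to the cis-(2R,4R)-flavan-4-ol F2 and leaves 11. The two are separated on silica.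

Step 4 is the second risk.
- The iodide is flanked by two oxygen substituents and reacts as an electron-rich phenoxide.
- It carries a chelating diketonate.
- Slow oxidative addition, protodeiodination and protodeboronation can therefore compete.

The fallback sets out from 2 and 7 (made from 6 as in step 4) and comes back at 8. The simple iodoketone 2 is coupled with 7 under the same catalyst to give the keto-aldehyde F3. Its phenol is deprotonated, and its aldehyde is masked in the flask at −40 °C as the lithium morpholide adduct F4. LiHMDS and ester 3 then carry out the crossed Claisen condensation on the methyl ketone. The 1 M HCl work-up releases the aldehyde again. In this way the diketone is built after the biaryl bond instead of before it.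

Step 5 is the third risk. The diketone could act as a carbon nucleophile (Knoevenagel or Michael addition) or suffer retro-Claisen cleavage during two days in KOH.

The fallback sets out from 6 and 1 and comes back at 9. The Claisen–Schmidt condensation is run before any diketone is present and gives the bromochalcone F5. Miyaura borylation turns it into the chalcone boronate F6. Suzuki coupling of F6 with 4 then delivers 9. Any flavanone formed under the coupling base is reopened by a short KOH/EtOH treatment before isolation.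

**Further compounds**
F1 | step 6 | racemic octa-O-benzyl biflavonoid | O=C1CC(c2cc(OCc3ccccc3)c(OCc3ccccc3)c(-c3c(OCc4ccccc4)cc(OCc4ccccc4)c4c(=O)cc(-c5ccc(OCc6ccccc6)c(OCc6ccccc6)c5)oc34)c2)Oc2cc(OCc3ccccc3)cc(OCc3ccccc3)c21
F2 | step 6 | cis-(2R,4R)-flavan-4-ol from the 2R enantiomer | O[C@@H]1C[C@H](c2cc(OCc3ccccc3)c(OCc3ccccc3)c(-c3c(OCc4ccccc4)cc(OCc4ccccc4)c4c(=O)cc(-c5ccc(OCc6ccccc6)c(OCc6ccccc6)c5)oc34)c2)Oc2cc(OCc3ccccc3)cc(OCc3ccccc3)c21
F3 | step 4 | 3-[3-acetyl-4,6-bis(benzyloxy)-2-hydroxyphenyl]-4,5-bis(benzyloxy)benzaldehyde | CC(=O)c1c(O)c(-c2cc(C=O)cc(OCc3ccccc3)c2OCc2ccccc2)c(OCc2ccccc2)cc1OCc1ccccc1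
F4 | step 4 | dilithium salt of the morpholine hemiaminal of F3 | [Li+].[Li+].CC(=O)c1c([O-])c(-c2cc(C([O-])N3CCOCC3)cc(OCc3ccccc3)c2OCc2ccccc2)c(OCc2ccccc2)cc1OCc1ccccc1
F5 | step 5 | (E)-1-[2,4-bis(benzyloxy)-6-hydroxyphenyl]-3-[3,4-bis(benzyloxy)-5-bromophenyl]prop-2-en-1-one | O=C(/C=C/c1cc(OCc2ccccc2)c(OCc2ccccc2)c(Br)c1)c1c(O)cc(OCc2ccccc2)cc1OCc1ccccc1
F6 | step 5 | (E)-1-[2,4-bis(benzyloxy)-6-hydroxyphenyl]-3-[3,4-bis(benzyloxy)-5-(4,4,5,5-tetramethyl-1,3,2-dioxaborolan-2-yl)phenyl]prop-2-en-1-one | O=C(/C=C/c1cc(OCc2ccccc2)c(OCc2ccccc2)c(B2OC(C)(C)C(C)(C)O2)c1)c1c(O)cc(OCc2ccccc2)cc1OCc1ccccc1
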